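**Plan**

1. In the 1,2-dioxane (O1–O2–C3–C4–C5–C6), C4–C5 is the only ring bond that touches neither an oxygen nor one of the stereocentres C3 and C6. The ring is therefore cut there (as C4=C5), after the side chain has been cut at the C(sp)–C(sp2) bond of the enyne and at the alkyne carbon.
2. The open-chain peroxide that remains is cut at C3–O2 (hydroperoxide plus a 1-alkyl-1-methoxyallene) and at C6–O1 (SN2 on an allylic mesylate).
3. Forward: an (R)-allylic hydroperoxide (from propane-1,3-diol) and the methoxyallene (from tetrahydrofuran) are joined to a mixed peroxyketal with a vinyl group on C3 and on C6. Ring-closing metathesis then makes the only ring, and diimide saturates it.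
4. The chain is finished afterwards: desilylation, oxidation, Ohira–Bestmann alkynylation and Sonogashira coupling with (E)-1-iodoundec-1-ene. Last, the CH2CH2OPMB arm on C6 becomes CH2CO2H.
5. Stereochemistry: C6 comes from a Sharpless kinetic resolution followed by an inverting peroxide displacement. C3 is set by acid-catalysed (anomeric) equilibration of the saturated ketal. The E alkene comes from syn hydrozirconation.

Key step: step 10

Assumption: the C3 epimer with axial methoxy and both carbon chains equatorial, which is the required (3R,6S) isomer, is taken to be the thermodynamically preferred ketal; methoxyallene, Cp2Zr(H)Cl and dimethyl (1-diazo-2-oxopropyl)phosphonate are bought.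

**Route**

Step 1
Reactants: 1 propane-1,3-diol
Product: 3 3-[(4-methoxyphenyl)methoxy]propan-1-ol, via sodium 3-hydroxypropan-1-olate 2 (not isolated)
Conditions: NaH (1 equiv), THF/DMF, 0 °C; then PMBCl (1 equiv), Bu4NI (cat.), rt
Reagents that add atoms: 4-methoxybenzyl chloride, COc1ccc(CCl)cc1
Why: Williamson ether synthesis on the monosodium alkoxide, which forms selectively when one equivalent of NaH is used, should give the mono-PMB ether of the symmetric diol.

Step 2
Reactants: 3 3-[(4-methoxyphenyl)methoxy]propan-1-ol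
Product: 4 3-[(4-methoxyphenyl)methoxy]propanal
Conditions: TEMPO (10 mol%), PhI(OAc)2 (1.1 equiv), CH2Cl2, rt
Reagents that add atoms: none
Why: Oxoammonium (TEMPO/PhI(OAc)2) oxidation of a primary alcohol stops at the aldehyde in anhydrous CH2Cl2 and leaves the PMB ether alone.

Step 3
Reactants: 4 3-[(4-methoxyphenyl)methoxy]propanal; 5 vinylmagnesium bromide
Product: 7 rac-5-[(4-methoxyphenyl)methoxy]pent-1-en-3-ol, via bromomagnesium 5-[(4-methoxyphenyl)methoxy]pent-1-en-3-olate 6 (not isolated)
Conditions: THF, −78 → 0 °C; aq. NH4Cl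
Reagents that add atoms: none
Why: Grignard 1,2-addition to the unhindered aldehyde should give the allylic alcohol as a racemate, the stereocentre being sorted in the next step.

Step 4
Reactants: 7 rac-5-[(4-methoxyphenyl)methoxy]pent-1-en-3-ol
Product: 8 (3S)-5-[(4-methoxyphenyl)methoxy]pent-1-en-3-ol
Conditions: Ti(OiPr)4 (cat.), D-(−)-diisopropyl tartrate, t-BuOOH (0.6 equiv), 4 Å MS, CH2Cl2, −20 °C
Reagents that add atoms: none
Why: Sharpless kinetic resolution: with D-(−)-diisopropyl tartrate the titanium tartrate–peroxide complex epoxidises the (R)-allylic alcohol much faster, so that the (S)-alcohol, whose carbinol carbon becomes C6 of the target, is recovered in rising enantiomeric purity as conversion passes one half.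

Step 5
Reactants: 8 (3S)-5-[(4-methoxyphenyl)methoxy]pent-1-en-3-ol
Product: 9 (3S)-5-[(4-methoxyphenyl)methoxy]pent-1-en-3-yl methanesulfonate
Conditions: MsCl, Et3N, CH2Cl2, −30 °C; cold aqueous work-up, used at once
Reagents that add atoms: methanesulfonyl chloride, CS(=O)(=O)Cl
Why: O-Sulfonylation (mesylation) does not touch the C–O bond, so the (S) configuration is kept, and the low temperature keeps the allylic mesylate from ionising.

Step 6
Reactants: 9 (3S)-5-[(4-methoxyphenyl)methoxy]pent-1-en-3-yl methanesulfonate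
Product: 10 1-({[(3R)-3-hydroperoxypent-4-en-1-yl]oxy}methyl)-4-methoxybenzene
Conditions: 50% aq. H2O2 (20 equiv), KOH (2 equiv), MeOH, 0 °C
Reagents that add atoms: hydrogen peroxide, OO
Why: SN2 displacement by hydroperoxide anion, an α-effect nucleophile that attacks 1-alken-3-yl sulfonates at the carbon bearing the leaving group like other anionic oxygen nucleophiles, should invert the centre and set the (R)-configured C–OO carbon that becomes C6.

Step 7
Reactants: 11 tetrahydrofuran
Product: 12 tert-butyl(4-iodobutoxy)diphenylsilane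
Conditions: TBDPSCl, NaI, MeCN, 55 °C
Reagents that add atoms: tert-butyl(chloro)diphenylsilane, CC(C)(C)[Si](Cl)(c1ccccc1)c1ccccc1; sodium iodide, [Na+].[I-]
Why: Silyl-promoted ether cleavage: tert-butyl(iodo)diphenylsilane formed in the flask silylates the ring oxygen and iodide opens the oxonium ion by SN2, a standard route to 4-iodobutyl silyl ethers.

Step 8
Reactants: 13 methoxyallene (1-methoxypropa-1,2-diene); 12 tert-butyl(4-iodobutoxy)diphenylsilane
Product: 15 tert-butyl[(5-methoxyhepta-5,6-dien-1-yl)oxy]diphenylsilane, via 1-lithio-1-methoxyallene 14 (not isolated)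
Conditions: n-BuLi, THF, −40 °C; then 12, −40 → 0 °C; Et3N-deactivated silica
Reagents that add atoms: none
Why: α-Lithiation of methoxyallene and SN2 alkylation with a primary iodide (the allene acting as a masked propenoyl anion) should give the 1-alkyl-1-methoxyallene, the silyl ether being inert to the organolithium at low temperature.

Step 9
Reactants: 10 1-({[(3R)-3-hydroperoxypent-4-en-1-yl]oxy}methyl)-4-methoxybenzene; 15 tert-butyl[(5-methoxyhepta-5,6-dien-1-yl)oxy]diphenylsilane
Product: 16 tert-butyl{[5-methoxy-5-({(3R)-5-[(4-methoxyphenyl)methoxy]pent-1-en-3-yl}peroxy)hept-6-en-1-yl]oxy}diphenylsilane (both epimers at the ketal carbon)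
Conditions: PPTS (5 mol%), CH2Cl2, −20 → 0 °C; Et3N quench
Reagents that add atoms: none
Why: Acid-catalysed perketalisation of an enol ether by a hydroperoxide: protonation of the central allene carbon gives a 1-methoxyallyl cation that the hydroperoxide should capture at the oxygen-bearing carbon under kinetic control, as alcohols do with alkoxyallenes, so that the O1–O2 and O2–C3 bonds and both vinyl groups are in place; C3 forms as both epimers and C6 is not involved.

Step 10
Reactants: 16 tert-butyl{[5-methoxy-5-({(3R)-5-[(4-methoxyphenyl)methoxy]pent-1-en-3-yl}peroxy)hept-6-en-1-yl]oxy}diphenylsilane (both epimers at the ketal carbon)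
Product: 17 tert-butyl{4-[(6R)-3-methoxy-6-{2-[(4-methoxyphenyl)methoxy]ethyl}-3,6-dihydro-1,2-dioxin-3-yl]butoxy}diphenylsilane (both C3 epimers)
Conditions: second-generation Grubbs catalyst RuCl2(=CHPh)(PCy3)(H2IMes) (5–10 mol%), CH2Cl2 (0.005 M), 40 °C, argon sparge
Reagents that add atoms: none
Why: Proposed new method: the ruthenium benzylidene should exchange onto the less hindered vinyl group at C6, and [2+2] cycloaddition with the vinyl group on the ketal carbon C3 followed by cycloreversion of the ruthenacyclobutane forms C4=C5 and releases ethene. The closest known reactions are ring-closing metathesis of N-allyl O-allyl hydroxylamines to 3,6-dihydro-1,2-oxazines and of mixed acrolein acetals of allylic alcohols, together with cross-metathesis of allylic dialkyl peroxides, which shows that an O–O bond can survive the carbene. The single ring closes as a six-membered 3,6-dihydro-1,2-dioxine by joining the two vinyl termini (diene ring-closing mode, cis alkene enforced by the ring), helped by the skewed C–O–O–C geometry of dialkyl peroxides and by the fully substituted C3. No stereocentre is created: C6 lies outside the metallacycle and keeps its configuration, and both C3 epimers should cyclise. The selectivity needed is chemoselectivity for the two terminal alkenes over the O–O bond and over olefin migration, secured by the absence of any other alkene or alkyne (the side chain is carried as a silyl ether) and by high dilution with removal of ethene.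

Step 11
Reactants: 17 tert-butyl{4-[(6R)-3-methoxy-6-{2-[(4-methoxyphenyl)methoxy]ethyl}-3,6-dihydro-1,2-dioxin-3-yl]butoxy}diphenylsilane (both C3 epimers)
Product: 18 tert-butyl{4-[(6S)-3-methoxy-6-{2-[(4-methoxyphenyl)methoxy]ethyl}-1,2-dioxan-3-yl]butoxy}diphenylsilane (both C3 epimers)
Conditions: KO2CN=NCO2K, AcOH, CH2Cl2, 0 °C → rt
Reagents that add atoms: none
Why: Diimide reduction: concerted syn transfer of two hydrogens from HN=NH to the cis ring alkene saturates C4=C5 without the O–O hydrogenolysis that metal-catalysed hydrogenation would cause, and the ethers and the ketal are inert (the descriptor at C6 changes to S only because C5 loses priority).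

Step 12
Reactants: 18 tert-butyl{4-[(6S)-3-methoxy-6-{2-[(4-methoxyphenyl)methoxy]ethyl}-1,2-dioxan-3-yl]butoxy}diphenylsilane (both C3 epimers)
Product: 19 tert-butyl{4-[(3R,6S)-3-methoxy-6-{2-[(4-methoxyphenyl)methoxy]ethyl}-1,2-dioxan-3-yl]butoxy}diphenylsilane
Conditions: CSA (10 mol%), MeOH, 3 Å MS, 0 °C → rt; NaHCO3; minor epimer resubmitted
Reagents that add atoms: methanol, CO
Why: Acid-catalysed ketal exchange (anomeric equilibration): reversible ionisation at C3 and recapture by methanol should funnel both epimers into the isomer with axial methoxy and both carbon chains equatorial, which is (3R,6S), while C6, the PMB ether and the TBDPS ether are not touched by catalytic CSA.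

Step 13
Reactants: 19 tert-butyl{4-[(3R,6S)-3-methoxy-6-{2-[(4-methoxyphenyl)methoxy]ethyl}-1,2-dioxan-3-yl]butoxy}diphenylsilane
Product: 20 4-[(3R,6S)-3-methoxy-6-{2-[(4-methoxyphenyl)methoxy]ethyl}-1,2-dioxan-3-yl]butan-1-ol
Conditions: TBAF, AcOH (1:1), THF, 0 °C → rt; Et3N-deactivated silica
Reagents that add atoms: none
Why: Fluoride-induced desilylation frees the primary alcohol, the acetic acid buffer keeping the medium from becoming basic enough for Kornblum–DeLaMare fragmentation at C6–H, and the δ-hydroxy ketal is kept away from acid so that it cannot close to a spiroketal.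

Step 14
Reactants: 20 4-[(3R,6S)-3-methoxy-6-{2-[(4-methoxyphenyl)methoxy]ethyl}-1,2-dioxan-3-yl]butan-1-ol
Product: 21 4-[(3R,6S)-3-methoxy-6-{2-[(4-methoxyphenyl)methoxy]ethyl}-1,2-dioxan-3-yl]butanal
Conditions: Dess–Martin periodinane, pyridine, CH2Cl2, 0 °C
Reagents that add atoms: none
Why: Dess–Martin oxidation of a primary alcohol to the aldehyde is compatible with dialkyl peroxides, and the pyridine buffer neutralises the acetic acid released so that the ketal is not exchanged.

Step 15
Reactants: 21 4-[(3R,6S)-3-methoxy-6-{2-[(4-methoxyphenyl)methoxy]ethyl}-1,2-dioxan-3-yl]butanal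
Product: 22 (3R,6S)-3-methoxy-6-{2-[(4-methoxyphenyl)methoxy]ethyl}-3-(pent-4-yn-1-yl)-1,2-dioxane
Conditions: dimethyl (1-diazo-2-oxopropyl)phosphonate, K2CO3, MeOH, 0 °C → rt
Reagents that add atoms: dimethyl (1-diazo-2-oxopropyl)phosphonate, COP(=O)(OC)C(=[N+]=[N-])C(C)=O
Why: Ohira–Bestmann modification of the Seyferth–Gilbert homologation: methanolysis of the reagent gives the dimethyl (diazomethyl)phosphonate anion, whose Horner–Wadsworth–Emmons-type addition to the aldehyde, loss of N2 and 1,2-hydride shift of the alkylidene carbene give the terminal alkyne under carbonate conditions too mild to deprotonate C6–H.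

Step 16
Reactants: 23 undec-1-yne
Product: 25 (E)-1-iodoundec-1-ene, via (E)-undec-1-enylzirconocene chloride 24 (not isolated)
Conditions: Cp2Zr(H)Cl, THF, rt; then I2, 0 °C
Reagents that add atoms: iodine, II
Why: Schwartz hydrozirconation adds Zr–H syn and anti-Markovnikov to the terminal alkyne and iodinolysis of the C–Zr bond proceeds with retention, which fixes the E geometry of the future C=C.

Step 17
Reactants: 22 (3R,6S)-3-methoxy-6-{2-[(4-methoxyphenyl)methoxy]ethyl}-3-(pent-4-yn-1-yl)-1,2-dioxane; 25 (E)-1-iodoundec-1-ene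
Product: 26 (3R,6S)-3-[(6E)-hexadec-6-en-4-yn-1-yl]-3-methoxy-6-{2-[(4-methoxyphenyl)methoxy]ethyl}-1,2-dioxane
Conditions: PdCl2(PPh3)2 (5 mol%), CuI (10 mol%), Et3N, THF, rt, degassed
Reagents that add atoms: none
Why: Sonogashira coupling (oxidative addition of the vinyl iodide to zerovalent palladium, transmetallation from the copper acetylide, reductive elimination) joins C(sp) to C(sp2) with retention of the E geometry at room temperature, conditions under which 1,2-dioxanes are known to persist.

Step 18
Reactants: 26 (3R,6S)-3-[(6E)-hexadec-6-en-4-yn-1-yl]-3-methoxy-6-{2-[(4-methoxyphenyl)methoxy]ethyl}-1,2-dioxane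
Product: 27 2-[(3S,6R)-6-[(6E)-hexadec-6-en-4-yn-1-yl]-6-methoxy-1,2-dioxan-3-yl]ethan-1-ol
Conditions: DDQ, CH2Cl2/pH 7 phosphate buffer, 0 °C
Reagents that add atoms: none
Why: Oxidative PMB cleavage: DDQ abstracts hydride from the electron-rich benzylic position and water hydrolyses the oxocarbenium ion, freeing the arm alcohol while the buffered medium spares the ketal, the peroxide and the enyne.

Step 19
Reactants: 27 2-[(3S,6R)-6-[(6E)-hexadec-6-en-4-yn-1-yl]-6-methoxy-1,2-dioxan-3-yl]ethan-1-ol
Product: 28 2-[(3S,6R)-6-[(6E)-hexadec-6-en-4-yn-1-yl]-6-methoxy-1,2-dioxan-3-yl]acetic acid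
Conditions: TEMPO (20 mol%), PhI(OAc)2 (2.5 equiv), MeCN/H2O, rt
Reagents that add atoms: water, O
Why: TEMPO/PhI(OAc)2 oxidation in aqueous acetonitrile passes through the aldehyde hydrate to the carboxylic acid under mild, slightly acidic conditions that leave the enyne, the peroxide and both stereocentres untouched.

**Compound list**

1 | propane-1,3-diol | OCCCO | starting material
2 | sodium 3-hydroxypropan-1-olate | [Na+].[O-]CCCO | intermediate (not isolated)
3 | 3-[(4-methoxyphenyl)methoxy]propan-1-ol | COc1ccc(COCCCO)cc1 | intermediate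
4 | 3-[(4-methoxyphenyl)methoxy]propanal | COc1ccc(COCCC=O)cc1 | intermediate
5 | vinylmagnesium bromide | C=C[Mg]Br | starting material
6 | bromomagnesium 5-[(4-methoxyphenyl)methoxy]pent-1-en-3-olate (racemic) | C=CC(CCOCc1ccc(OC)cc1)O[Mg]Br | intermediate (not isolated)
7 | rac-5-[(4-methoxyphenyl)methoxy]pent-1-en-3-ol | C=CC(O)CCOCc1ccc(OC)cc1 | intermediate
8 | (3S)-5-[(4-methoxyphenyl)methoxy]pent-1-en-3-ol | C=C[C@@H](O)CCOCc1ccc(OC)cc1 | intermediate
9 | (3S)-5-[(4-methoxyphenyl)methoxy]pent-1-en-3-yl methanesulfonate | C=C[C@@H](OS(C)(=O)=O)CCOCc1ccc(OC)cc1 | intermediate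
10 | 1-({[(3R)-3-hydroperoxypent-4-en-1-yl]oxy}methyl)-4-methoxybenzene | C=C[C@H](OO)CCOCc1ccc(OC)cc1 | intermediate
11 | tetrahydrofuran | C1CCOC1 | starting material
12 | tert-butyl(4-iodobutoxy)diphenylsilane | CC(C)(C)[Si](c1ccccc1)(c1ccccc1)OCCCCI | intermediate
13 | methoxyallene (1-methoxypropa-1,2-diene) | C=C=COC | starting material
14 | 1-lithio-1-methoxyallene | [Li]C(OC)=C=C | intermediate (not isolated)
15 | tert-butyl[(5-methoxyhepta-5,6-dien-1-yl)oxy]diphenylsilane | C=C=C(OC)CCCCO[Si](c1ccccc1)(c1ccccc1)C(C)(C)C | intermediate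
16 | tert-butyl{[5-methoxy-5-({(3R)-5-[(4-methoxyphenyl)methoxy]pent-1-en-3-yl}peroxy)hept-6-en-1-yl]oxy}diphenylsilane, both epimers at the ketal carbon | CC(C)(C)[Si](c1ccccc1)(c1ccccc1)OCCCCC(OC)(C=C)OO[C@@H](C=C)CCOCc1ccc(OC)cc1 | intermediate
17 | tert-butyl{4-[(6R)-3-methoxy-6-{2-[(4-methoxyphenyl)methoxy]ethyl}-3,6-dihydro-1,2-dioxin-3-yl]butoxy}diphenylsilane, both C3 epimers | CC(C)(C)[Si](c1ccccc1)(c1ccccc1)OCCCCC1(OC)C=C[C@@H](CCOCc2ccc(OC)cc2)OO1 | intermediate
18 | tert-butyl{4-[(6S)-3-methoxy-6-{2-[(4-methoxyphenyl)methoxy]ethyl}-1,2-dioxan-3-yl]butoxy}diphenylsilane, both C3 epimers | CC(C)(C)[Si](c1ccccc1)(c1ccccc1)OCCCCC1(OC)CC[C@@H](CCOCc2ccc(OC)cc2)OO1 | intermediate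
19 | tert-butyl{4-[(3R,6S)-3-methoxy-6-{2-[(4-methoxyphenyl)methoxy]ethyl}-1,2-dioxan-3-yl]butoxy}diphenylsilane | CC(C)(C)[Si](c1ccccc1)(c1ccccc1)OCCCC[C@]1(OC)CC[C@@H](CCOCc2ccc(OC)cc2)OO1 | intermediate
20 | 4-[(3R,6S)-3-methoxy-6-{2-[(4-methoxyphenyl)methoxy]ethyl}-1,2-dioxan-3-yl]butan-1-ol | OCCCC[C@]1(OC)CC[C@@H](CCOCc2ccc(OC)cc2)OO1 | intermediate
21 | 4-[(3R,6S)-3-methoxy-6-{2-[(4-methoxyphenyl)methoxy]ethyl}-1,2-dioxan-3-yl]butanal | O=CCCC[C@]1(OC)CC[C@@H](CCOCc2ccc(OC)cc2)OO1 | intermediate
22 | (3R,6S)-3-methoxy-6-{2-[(4-methoxyphenyl)methoxy]ethyl}-3-(pent-4-yn-1-yl)-1,2-dioxane | C#CCCC[C@]1(OC)CC[C@@H](CCOCc2ccc(OC)cc2)OO1 | intermediate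
23 | undec-1-yne | C#CCCCCCCCCC | starting material
24 | (E)-undec-1-enylzirconocene chloride (cyclopentadienyl rings written η1 in the SMILES) | CCCCCCCCC/C=C/[Zr](Cl)(C1C=CC=C1)C1C=CC=C1 | intermediate (not isolated)
25 | (E)-1-iodoundec-1-ene | CCCCCCCCC/C=C/I | intermediate
26 | (3R,6S)-3-[(6E)-hexadec-6-en-4-yn-1-yl]-3-methoxy-6-{2-[(4-methoxyphenyl)methoxy]ethyl}-1,2-dioxane | CCCCCCCCC/C=C/C#CCCC[C@]1(OC)CC[C@@H](CCOCc2ccc(OC)cc2)OO1 | intermediate
27 | 2-[(3S,6R)-6-[(6E)-hexadec-6-en-4-yn-1-yl]-6-methoxy-1,2-dioxan-3-yl]ethan-1-ol | CCCCCCCCC/C=C/C#CCCC[C@]1(OC)CC[C@@H](CCO)OO1 | intermediate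
28 | 2-[(3S,6R)-6-[(6E)-hexadec-6-en-4-yn-1-yl]-6-methoxy-1,2-dioxan-3-yl]acetic acid | CCCCCCCCC/C=C/C#CCCC[C@]1(OC)CC[C@@H](CC(=O)O)OO1 | target

**Step count and risks**

Total: 19 steps. Longest linear sequence: 16 steps (steps 1–6, 9–15, 17–19); steps 7–8 and step 16 are side branches.

Steps most likely to fail:

Step 10 (ring-closing metathesis). The carbene loaded on the C6 vinyl group may fail to engage the hindered vinyl group on the fully substituted C3, leaving time for olefin migration or ruthenium-induced O–O cleavage. The fallback sets out from 10 and 15 and returns to the route at 19. Hydroperoxide 10 is capped with 3,4-dihydro-2H-pyran (PPTS, CH2Cl2) as 2-({(3R)-5-[(4-methoxyphenyl)methoxy]pent-1-en-3-yl}peroxy)oxane F1. Allene 15 is hydrolysed (aqueous oxalic acid, THF) to 7-{[tert-butyl(diphenyl)silyl]oxy}hept-1-en-3-one F2. Cross-metathesis of F1 with the unhindered enone F2 (RuCl2(=CHPh)(PCy3)(H2IMes), CH2Cl2, 40 °C), a reaction type in which allylic dialkyl peroxides are known to survive, should give (6E,8R)-1-{[tert-butyl(diphenyl)silyl]oxy}-10-[(4-methoxyphenyl)methoxy]-8-(oxan-2-ylperoxy)dec-6-en-5-one F3. Diimide (KO2CN=NCO2K, AcOH) should then give (8S)-1-{[tert-butyl(diphenyl)silyl]oxy}-10-[(4-methoxyphenyl)methoxy]-8-(oxan-2-ylperoxy)decan-5-one F4. CSA in methanol removes the tetrahydropyranyl group; the freed hydroperoxide adds to the ketone and the cyclic peroxyhemiketal is methylated under the same thermodynamic control as in step 12, giving 19.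

Step 9 (hydroperoxide addition to the methoxyallene). Proton-induced isomerisation or oligomerisation of the alkoxyallene may outrun capture by the hydroperoxide, or the methoxyallyl cation may be captured at its terminal carbon. The fallback sets out from 15 and returns at 16. Methanol is added to 15 (PPTS, MeOH, 0 °C; the known alcohol addition to alkoxyallenes) to give the storable ketal tert-butyl[(5,5-dimethoxyhept-6-en-1-yl)oxy]diphenylsilane F5. F5, used in excess, is then exchanged with hydroperoxide 10 under CSA catalysis in CH2Cl2 over 5 Å molecular sieves, which take up the methanol and drive the acetal exchange to 16.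

Step 6 (peroxide displacement). In aqueous alkaline methanol the allylic mesylate may undergo solvolysis or E2 loss of methanesulfonic acid, and the product hydroperoxide may be alkylated a second time to the symmetric dialkyl peroxide. The fallback sets out from 9 and returns at 10. Mesylate 9 is treated with the monoprotected nucleophile 2-methoxyprop-2-yl hydroperoxide and CsOH·H2O in DMF at 0 °C (aprotic SN2, no second alkylation possible) to give 1-methoxy-4-[({(3R)-3-[(2-methoxypropan-2-yl)peroxy]pent-4-en-1-yl}oxy)methyl]benzene F6. Aqueous acetic acid in THF then releases hydroperoxide 10.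

**Further compounds**

F1 | step 10 | 2-({(3R)-5-[(4-methoxyphenyl)methoxy]pent-1-en-3-yl}peroxy)oxane (both acetal epimers) | C=C[C@H](OOC1CCCCO1)CCOCc2ccc(OC)cc2
F2 | step 10 | 7-{[tert-butyl(diphenyl)silyl]oxy}hept-1-en-3-one | C=CC(=O)CCCCO[Si](c1ccccc1)(c1ccccc1)C(C)(C)C
F3 | step 10 | (6E,8R)-1-{[tert-butyl(diphenyl)silyl]oxy}-10-[(4-methoxyphenyl)methoxy]-8-(oxan-2-ylperoxy)dec-6-en-5-one | CC(C)(C)[Si](c1ccccc1)(c1ccccc1)OCCCCC(=O)/C=C/[C@H](OOC1CCCCO1)CCOCc2ccc(OC)cc2
F4 | step 10 | (8S)-1-{[tert-butyl(diphenyl)silyl]oxy}-10-[(4-methoxyphenyl)methoxy]-8-(oxan-2-ylperoxy)decan-5-one | CC(C)(C)[Si](c1ccccc1)(c1ccccc1)OCCCCC(=O)CC[C@H](OOC1CCCCO1)CCOCc2ccc(OC)cc2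
F5 | step 9 | tert-butyl[(5,5-dimethoxyhept-6-en-1-yl)oxy]diphenylsilane | C=CC(OC)(OC)CCCCO[Si](c1ccccc1)(c1ccccc1)C(C)(C)C
F6 | step 6 | 1-methoxy-4-[({(3R)-3-[(2-methoxypropan-2-yl)peroxy]pent-4-en-1-yl}oxy)methyl]benzene | C=C[C@H](OOC(C)(C)OC)CCOCc1ccc(OC)cc1
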